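**Retrosynthetic overview**
1. The sulfate goes on last, onto the only free hydroxyl of a tribenzyl-protected isolariciresinol. The two hydroxymethyl groups are told apart by origin: C2–CH2O comes from an aldehyde (carried as a silyl ether), C3–CH2OH from a malonate ester.
2. Ring B is closed in one operation by a formal [3+3] annulation of an aryl donor–acceptor cyclopropane with an O-benzyl vanillyl bromide, forming C3–C4 and C1–C8a. The cyclopropane bond C1–C3 is a temporary ring that stores C1 as a latent cation and C3 as a latent enolate.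
3. Enabling feature: the oxygen para to C1 on the pendant guaiacyl ring (ring C) lets C1 ionise easily, and the two esters make C3 the acceptor carbon. In ring A the C6 methoxy group is para to C8a and the C7 oxygen is para to the carbon bearing C4, so the vanillyl unit is electrophilic at C4 and then nucleophilic at C8a.
4. The cyclopropane comes from coniferaldehyde and dimethyl bromomalonate by an organocatalytic Michael-initiated ring closure that sets C2. C1 is then set by C2 in the ring closure, and C3 by equilibration after loss of one ester.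
5. Ring order: rings A and C are bought; the three-membered ring is made first and traded for ring B.

Key step: step 6

Remark: the target is drawn as the free hydrogen sulfate, so it is carried as its sodium salt and set free with one equivalent of HCl in the last step; locants C1–C8a follow the tetralin numbering of the target (C1 aryl-bearing, C2 sulfooxymethyl-bearing, C3 hydroxymethyl-bearing, C4 the benzylic CH2).

**Route**

Step 1
Reactants: 1 coniferaldehyde, (E)-3-(4-hydroxy-3-methoxyphenyl)prop-2-enal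
Product: 2 (E)-3-[4-(benzyloxy)-3-methoxyphenyl]prop-2-enal
Conditions: BnBr (1.1 equiv), K2CO3 (1.5 equiv), DMF, 23 °C
Reagents that add atoms: benzyl bromide, BrCc1ccccc1
Why: Williamson ether synthesis on the phenoxide, the most nucleophilic site, should give a benzyl ether that survives Lewis acid, hydride and base and falls only in the final hydrogenolysis; no stereocentre is formed and the E alkene is untouched.

Step 2
Reactants: 2 (E)-3-[4-(benzyloxy)-3-methoxyphenyl]prop-2-enal; 3 dimethyl 2-bromomalonate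
Product: 4 dimethyl (2S,3R)-2-[4-(benzyloxy)-3-methoxyphenyl]-3-formylcyclopropane-1,1-dicarboxylate
Conditions: (S)-2-[diphenyl(trimethylsilyloxy)methyl]pyrrolidine (20 mol%), 2,6-lutidine (1.1 equiv), CH2Cl2, 0 °C
Reagents that add atoms: none
Why: Organocatalytic Michael-initiated ring closure, in which the malonate carbon adds to the iminium ion of 2 on the face left open by the diphenyl(silyloxy)methyl group of the (S)-catalyst and the resulting enamine displaces bromide (3-exo-tet), should set the formyl-bearing carbon (future C2) and place aryl and formyl trans.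

Step 3
Reactants: 4 dimethyl (2S,3R)-2-[4-(benzyloxy)-3-methoxyphenyl]-3-formylcyclopropane-1,1-dicarboxylate
Product: 5 dimethyl (2S,3R)-2-[4-(benzyloxy)-3-methoxyphenyl]-3-(hydroxymethyl)cyclopropane-1,1-dicarboxylate
Conditions: NaBH4 (0.6 equiv), MeOH–CH2Cl2, −20 °C; pH 7 buffer
Reagents that add atoms: none
Why: Chemoselective borohydride reduction of the aldehyde beside two esters should give the primary alcohol without touching a stereocentre, and the cold neutral quench with direct use of 5 is meant to suppress lactonisation onto the cis ester.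

Step 4
Reactants: 5 dimethyl (2S,3R)-2-[4-(benzyloxy)-3-methoxyphenyl]-3-(hydroxymethyl)cyclopropane-1,1-dicarboxylate
Product: 6 dimethyl (2S,3R)-2-[4-(benzyloxy)-3-methoxyphenyl]-3-({[tri(propan-2-yl)silyl]oxy}methyl)cyclopropane-1,1-dicarboxylate
Conditions: iPr3SiCl (1.3 equiv), imidazole (2.5 equiv), DMF, 0 to 23 °C
Reagents that add atoms: chloro(triisopropyl)silane, CC(C)[Si](Cl)(C(C)C)C(C)C
Why: Silylation of the primary alcohol removes the lactonisation pathway and installs a bulky ether that should tolerate MgI2, hot chloride, methoxide, LiAlH4 and NaH and yet be cleaved by fluoride beside benzyl ethers.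

Step 5
Reactants: 7 [4-(benzyloxy)-3-methoxyphenyl]methanol
Product: 8 1-(benzyloxy)-4-(bromomethyl)-2-methoxybenzene
Conditions: PBr3 (0.4 equiv), Et2O, 0 °C
Reagents that add atoms: phosphorus tribromide, BrP(Br)Br
Why: Standard conversion of a benzylic alcohol into its bromide through the phosphite ester (SN2 by bromide) should give the electron-rich bromide, which is used at once.

Step 6
Reactants: 6 dimethyl (2S,3R)-2-[4-(benzyloxy)-3-methoxyphenyl]-3-({[tri(propan-2-yl)silyl]oxy}methyl)cyclopropane-1,1-dicarboxylate; 8 1-(benzyloxy)-4-(bromomethyl)-2-methoxybenzene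
Product: 11 dimethyl (1S,2R)-7-(benzyloxy)-1-[4-(benzyloxy)-3-methoxyphenyl]-6-methoxy-2-({[tri(propan-2-yl)silyl]oxy}methyl)-1,2,3,4-tetrahydronaphthalene-3,3-dicarboxylate, via iodo magnesium enolate 9 (not isolated), via benzylated benzylic iodide 10 (not isolated)
Conditions: MgI2·OEt2 (1.2 equiv), 2,6-di-tert-butyl-4-methylpyridine (1.3 equiv), 4 Å MS, CH2Cl2, 0 °C; 8 (1.2 equiv) added over 2 h; then 35 °C
Reagents that add atoms: none
Why: Proposed new method: MgI2 binds the two esters of 6 and iodide opens the strained C1–C3 bond at the benzylic donor carbon C1 to give the γ-iodo magnesium malonate enolate 9, whose C3 is benzylated by 8 (as the benzylic iodide after halide exchange) to form C3–C4 in 10; the closest known reaction types are the MgI2-mediated ring expansion of activated cyclopropanes with imines, which runs through the same iodide-opened enolate, and Lewis-acid (3+2) and (3+3) annulations of donor–acceptor cyclopropanes. The secondary benzylic iodide of 10 then ionises, helped by the para benzyloxy group of ring C, and ring A attacks the cation through C8a with loss of a proton to the hindered pyridine, which forms C1–C8a and closes ring B. This closure is a 6-exo-trig Friedel–Crafts alkylation as seen from the cationic C1 (its π bond to ring C lies outside the new ring, the arene bond C4a–C8a inside it). C1 is the only stereocentre formed and is controlled by C2: allylic strain in the planar, quinone-methide-like cation turns the C2 hydrogen toward ring C, so ring A should add to the face that places the C1 aryl and C2 silyloxymethyl groups trans and both equatorial (1S), and since C1 is planar at that stage both C1 epimers of 9 and 10, and any cis isomer of 6, converge on 11, while C2 is untouched and C3 bears two like esters. The step needs C3–C4 to form before C1–C8a (iodide should outrun the weakly nucleophilic arene of 8 as the ring-opening nucleophile, so that no uncontrolled intermolecular arylation at C1 occurs), C- over O-alkylation of the chelated enolate, and attack para and not ortho to the C6 methoxy group, which that methoxy group and the crowding of the ortho site secure. Reclosure of 9 to 6 is harmless and slow addition of 8 limits its self-condensation.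

Step 7
Reactants: 11 dimethyl (1S,2R)-7-(benzyloxy)-1-[4-(benzyloxy)-3-methoxyphenyl]-6-methoxy-2-({[tri(propan-2-yl)silyl]oxy}methyl)-1,2,3,4-tetrahydronaphthalene-3,3-dicarboxylate
Product: 13 methyl (1S,2R,3R)-7-(benzyloxy)-1-[4-(benzyloxy)-3-methoxyphenyl]-6-methoxy-2-({[tri(propan-2-yl)silyl]oxy}methyl)-1,2,3,4-tetrahydronaphthalene-3-carboxylate, via monoester C3 epimers 12 (not isolated)
Conditions: LiCl (3 equiv), H2O (1.05 equiv), DMSO, 150 °C; then 23 °C, NaOMe (1.5 equiv), MeOH, 50 °C
Reagents that add atoms: none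
Why: Krapcho dealkoxycarbonylation (chloride attacks an ester methyl group, the carboxylate loses CO2, the ester enolate is protonated by the one equivalent of water) should give both C3 epimers 12, and methoxide then equilibrates the one acidic C–H, at C3, toward the all-trans isomer with aryl, silyloxymethyl and ester groups all equatorial, so that C3 (R) is set under thermodynamic control by C1 and C2.

Step 8
Reactants: 13 methyl (1S,2R,3R)-7-(benzyloxy)-1-[4-(benzyloxy)-3-methoxyphenyl]-6-methoxy-2-({[tri(propan-2-yl)silyl]oxy}methyl)-1,2,3,4-tetrahydronaphthalene-3-carboxylate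
Product: 14 [(1S,2R,3R)-7-(benzyloxy)-1-[4-(benzyloxy)-3-methoxyphenyl]-6-methoxy-2-({[tri(propan-2-yl)silyl]oxy}methyl)-1,2,3,4-tetrahydronaphthalen-3-yl]methanol
Conditions: LiAlH4 (1.0 equiv), THF, 0 °C
Reagents that add atoms: none
Why: Hydride reduction of the ester to the primary alcohol is faster than enolisation, so C3 should keep its configuration, and silyl and benzyl ethers are inert.

Step 9
Reactants: 14 [(1S,2R,3R)-7-(benzyloxy)-1-[4-(benzyloxy)-3-methoxyphenyl]-6-methoxy-2-({[tri(propan-2-yl)silyl]oxy}methyl)-1,2,3,4-tetrahydronaphthalen-3-yl]methanol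
Product: 15 {[(1S,2R,3R)-7-(benzyloxy)-3-[(benzyloxy)methyl]-1-[4-(benzyloxy)-3-methoxyphenyl]-6-methoxy-1,2,3,4-tetrahydronaphthalen-2-yl]methoxy}tri(propan-2-yl)silane
Conditions: NaH (1.3 equiv), BnBr (1.3 equiv), Bu4NI (0.1 equiv), THF–DMF, 0 to 23 °C
Reagents that add atoms: benzyl bromide, BrCc1ccccc1
Why: Williamson etherification masks the C3 hydroxymethyl group as a third benzyl ether so that every group except the sulfate falls in one final hydrogenolysis, and iodide catalysis at low temperature should keep the bulky silyl group from migrating.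

Step 10
Reactants: 15 {[(1S,2R,3R)-7-(benzyloxy)-3-[(benzyloxy)methyl]-1-[4-(benzyloxy)-3-methoxyphenyl]-6-methoxy-1,2,3,4-tetrahydronaphthalen-2-yl]methoxy}tri(propan-2-yl)silane
Product: 16 [(1S,2R,3R)-7-(benzyloxy)-3-[(benzyloxy)methyl]-1-[4-(benzyloxy)-3-methoxyphenyl]-6-methoxy-1,2,3,4-tetrahydronaphthalen-2-yl]methanol
Conditions: Bu4NF (1.5 equiv), THF, 23 °C
Reagents that add atoms: none
Why: Fluoride-driven cleavage of the Si–O bond (strong Si–F bond) should free only the C2 hydroxymethyl group, the single hydroxyl of 16.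

Step 11
Reactants: 16 [(1S,2R,3R)-7-(benzyloxy)-3-[(benzyloxy)methyl]-1-[4-(benzyloxy)-3-methoxyphenyl]-6-methoxy-1,2,3,4-tetrahydronaphthalen-2-yl]methanol
Product: 18 sodium [(1S,2R,3R)-7-(benzyloxy)-3-[(benzyloxy)methyl]-1-[4-(benzyloxy)-3-methoxyphenyl]-6-methoxy-1,2,3,4-tetrahydronaphthalen-2-yl]methyl sulfate, via pyridinium sulfate 17 (not isolated)
Conditions: SO3·pyridine (3 equiv), pyridine, 40 °C; then aq NaHCO3, 0 °C
Reagents that add atoms: sulfur trioxide pyridine complex, O=S(=O)([O-])[n+]1ccccc1; sodium hydrogen carbonate, [Na+].OC([O-])=O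
Why: O-Sulfonation of the only free hydroxyl by the SO3 pyridine complex should give the sulfate monoester, isolated as its stable sodium salt after cation exchange with NaHCO3; no stereocentre is involved.

Step 12
Reactants: 18 sodium [(1S,2R,3R)-7-(benzyloxy)-3-[(benzyloxy)methyl]-1-[4-(benzyloxy)-3-methoxyphenyl]-6-methoxy-1,2,3,4-tetrahydronaphthalen-2-yl]methyl sulfate
Product: 20 [(1S,2R,3R)-7-hydroxy-1-(4-hydroxy-3-methoxyphenyl)-3-(hydroxymethyl)-6-methoxy-1,2,3,4-tetrahydronaphthalen-2-yl]methyl hydrogen sulfate (CNP0184747.1), via sodium salt of the target 19 (not isolated)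
Conditions: H2 (1 atm), 10% Pd/C, MeOH–THF, 23 °C; filter; HCl (1.00 equiv, 0.1 M aq), 0 °C; C18 desalting, lyophilise
Reagents that add atoms: none
Why: Heterogeneous hydrogenolysis should cleave the two aryl benzyl ethers and the alkyl benzyl ether while the sulfate monoester anion, the C1–aryl bonds and the three stereocentres stay untouched, and one equivalent of HCl at 0 °C then protonates the sulfate to the hydrogen sulfate as drawn.

**Compound list**
1 | coniferaldehyde, (E)-3-(4-hydroxy-3-methoxyphenyl)prop-2-enal | COc1cc(/C=C/C=O)ccc1O | starting material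
2 | (E)-3-[4-(benzyloxy)-3-methoxyphenyl]prop-2-enal | COc1cc(/C=C/C=O)ccc1OCc1ccccc1 | intermediate
3 | dimethyl 2-bromomalonate | COC(=O)C(Br)C(=O)OC | starting material
4 | dimethyl (2S,3R)-2-[4-(benzyloxy)-3-methoxyphenyl]-3-formylcyclopropane-1,1-dicarboxylate (aryl and formyl trans) | O=C[C@@H]1[C@@H](c2ccc(OCc3ccccc3)c(OC)c2)C1(C(=O)OC)C(=O)OC | intermediate
5 | dimethyl (2S,3R)-2-[4-(benzyloxy)-3-methoxyphenyl]-3-(hydroxymethyl)cyclopropane-1,1-dicarboxylate | OC[C@@H]1[C@@H](c2ccc(OCc3ccccc3)c(OC)c2)C1(C(=O)OC)C(=O)OC | intermediate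
6 | dimethyl (2S,3R)-2-[4-(benzyloxy)-3-methoxyphenyl]-3-({[tri(propan-2-yl)silyl]oxy}methyl)cyclopropane-1,1-dicarboxylate | CC(C)[Si](OC[C@@H]1[C@@H](c2ccc(OCc3ccccc3)c(OC)c2)C1(C(=O)OC)C(=O)OC)(C(C)C)C(C)C | intermediate
7 | [4-(benzyloxy)-3-methoxyphenyl]methanol | OCc1ccc(OCc2ccccc2)c(OC)c1 | starting material
8 | 1-(benzyloxy)-4-(bromomethyl)-2-methoxybenzene | BrCc1ccc(OCc2ccccc2)c(OC)c1 | intermediate
9 | iodomagnesium enolate of dimethyl 2-[(2R)-1-[4-(benzyloxy)-3-methoxyphenyl]-1-iodo-3-{[tri(propan-2-yl)silyl]oxy}propan-2-yl]malonate, both epimers at the iodo-bearing carbon, formed in the flask | COC(=O)C(=C(OC)O[Mg]I)[C@H](CO[Si](C(C)C)(C(C)C)C(C)C)C(I)c1ccc(OCc2ccccc2)c(OC)c1 | intermediate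
10 | dimethyl 2-[4-(benzyloxy)-3-methoxybenzyl]-2-[(2R)-1-[4-(benzyloxy)-3-methoxyphenyl]-1-iodo-3-{[tri(propan-2-yl)silyl]oxy}propan-2-yl]malonate, both epimers at the iodo-bearing carbon, formed in the flask | COC(=O)C(Cc1ccc(OCc2ccccc2)c(OC)c1)(C(=O)OC)[C@H](CO[Si](C(C)C)(C(C)C)C(C)C)C(I)c1ccc(OCc2ccccc2)c(OC)c1 | intermediate
11 | dimethyl (1S,2R)-7-(benzyloxy)-1-[4-(benzyloxy)-3-methoxyphenyl]-6-methoxy-2-({[tri(propan-2-yl)silyl]oxy}methyl)-1,2,3,4-tetrahydronaphthalene-3,3-dicarboxylate | COc1cc([C@H]2c3cc(OCc4ccccc4)c(OC)cc3CC(C(=O)OC)(C(=O)OC)[C@@H]2CO[Si](C(C)C)(C(C)C)C(C)C)ccc1OCc1ccccc1 | intermediate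
12 | methyl (1S,2R)-7-(benzyloxy)-1-[4-(benzyloxy)-3-methoxyphenyl]-6-methoxy-2-({[tri(propan-2-yl)silyl]oxy}methyl)-1,2,3,4-tetrahydronaphthalene-3-carboxylate, both C3 epimers, formed in the flask | COc1cc([C@H]2c3cc(OCc4ccccc4)c(OC)cc3CC(C(=O)OC)[C@@H]2CO[Si](C(C)C)(C(C)C)C(C)C)ccc1OCc1ccccc1 | intermediate
13 | methyl (1S,2R,3R)-7-(benzyloxy)-1-[4-(benzyloxy)-3-methoxyphenyl]-6-methoxy-2-({[tri(propan-2-yl)silyl]oxy}methyl)-1,2,3,4-tetrahydronaphthalene-3-carboxylate (all-trans) | COc1cc([C@H]2c3cc(OCc4ccccc4)c(OC)cc3C[C@@H](C(=O)OC)[C@@H]2CO[Si](C(C)C)(C(C)C)C(C)C)ccc1OCc1ccccc1 | intermediate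
14 | [(1S,2R,3R)-7-(benzyloxy)-1-[4-(benzyloxy)-3-methoxyphenyl]-6-methoxy-2-({[tri(propan-2-yl)silyl]oxy}methyl)-1,2,3,4-tetrahydronaphthalen-3-yl]methanol | COc1cc([C@H]2c3cc(OCc4ccccc4)c(OC)cc3C[C@@H](CO)[C@@H]2CO[Si](C(C)C)(C(C)C)C(C)C)ccc1OCc1ccccc1 | intermediate
15 | {[(1S,2R,3R)-7-(benzyloxy)-3-[(benzyloxy)methyl]-1-[4-(benzyloxy)-3-methoxyphenyl]-6-methoxy-1,2,3,4-tetrahydronaphthalen-2-yl]methoxy}tri(propan-2-yl)silane | COc1cc([C@H]2c3cc(OCc4ccccc4)c(OC)cc3C[C@@H](COCc3ccccc3)[C@@H]2CO[Si](C(C)C)(C(C)C)C(C)C)ccc1OCc1ccccc1 | intermediate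
16 | [(1S,2R,3R)-7-(benzyloxy)-3-[(benzyloxy)methyl]-1-[4-(benzyloxy)-3-methoxyphenyl]-6-methoxy-1,2,3,4-tetrahydronaphthalen-2-yl]methanol | COc1cc([C@H]2c3cc(OCc4ccccc4)c(OC)cc3C[C@@H](COCc3ccccc3)[C@@H]2CO)ccc1OCc1ccccc1 | intermediate
17 | pyridinium [(1S,2R,3R)-7-(benzyloxy)-3-[(benzyloxy)methyl]-1-[4-(benzyloxy)-3-methoxyphenyl]-6-methoxy-1,2,3,4-tetrahydronaphthalen-2-yl]methyl sulfate, formed in the flask | COc1cc([C@H]2c3cc(OCc4ccccc4)c(OC)cc3C[C@@H](COCc3ccccc3)[C@@H]2COS(=O)(=O)[O-])ccc1OCc1ccccc1.c1cc[nH+]cc1 | intermediate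
18 | sodium [(1S,2R,3R)-7-(benzyloxy)-3-[(benzyloxy)methyl]-1-[4-(benzyloxy)-3-methoxyphenyl]-6-methoxy-1,2,3,4-tetrahydronaphthalen-2-yl]methyl sulfate | COc1cc([C@H]2c3cc(OCc4ccccc4)c(OC)cc3C[C@@H](COCc3ccccc3)[C@@H]2COS(=O)(=O)[O-])ccc1OCc1ccccc1.[Na+] | intermediate
19 | sodium [(1S,2R,3R)-7-hydroxy-1-(4-hydroxy-3-methoxyphenyl)-3-(hydroxymethyl)-6-methoxy-1,2,3,4-tetrahydronaphthalen-2-yl]methyl sulfate, formed in the flask | COc1cc([C@H]2c3cc(O)c(OC)cc3C[C@@H](CO)[C@@H]2COS(=O)(=O)[O-])ccc1O.[Na+] | intermediate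
20 | [(1S,2R,3R)-7-hydroxy-1-(4-hydroxy-3-methoxyphenyl)-3-(hydroxymethyl)-6-methoxy-1,2,3,4-tetrahydronaphthalen-2-yl]methyl hydrogen sulfate (CNP0184747.1) | COc1cc([C@H]2c3cc(O)c(OC)cc3C[C@@H](CO)[C@@H]2COS(=O)(=O)O)ccc1O | target

**Step count and risks**
Total: 12 steps. Longest linear sequence: 11 steps (steps 1–4 and 6–12); step 5 is a one-step side branch.

Most likely to fail, in this order:

Step 6 (proposed method). The chelated magnesium enolate may be benzylated too slowly. Competing processes could then take over: O-cyclisation of the enolate onto C1 with loss of methyl iodide to a γ-lactone, loss of HI across C1–C2 (which erases C2), self-condensation of the benzylic bromide, or direct arylation of C1 before C3–C4 exists (which would fix C1 without control). The fallback uses known chemistry, sets out from 6 and comes back at 11. Sc(OTf)3-catalysed methanolysis (MeOH, CH2Cl2, 23 °C) opens the C1–C3 bond to the γ-methoxy malonate dimethyl 2-[(2R)-1-[4-(benzyloxy)-3-methoxyphenyl]-1-methoxy-3-{[tri(propan-2-yl)silyl]oxy}propan-2-yl]malonate F1, a mixture of C1 epimers. Its sodium enolate (NaH, DMF, 0 °C) is benzylated with 8 to the quaternary malonate F2. BF3·OEt2 in CH2Cl2 at −40 °C then ionises the benzylic methyl ether and closes ring B by the same stereoconvergent Friedel–Crafts alkylation to give 11.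

Step 7. The thermodynamic preference at C3 may be too small, or equilibration may be slower than ester cleavage, so that the C3 epimer is carried along. The fallback sets C3 kinetically; it sets out from 12 (worked up after the chloride stage) and comes back at 16.
- LiN(iPr)2 and then PhSeBr (THF, −78 °C) should give the C3 phenylselanyl derivative of 12, F3.
- H2O2 oxidises it to the selenoxide F4, which should eliminate toward the benzylic C4–H to the conjugated 3,4-unsaturated ester F5.
- iBu2AlH (toluene, −78 °C) reduces the ester to the allylic alcohol F6.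
- NaH and BnBr give the allylic benzyl ether F7.
- Bu4NF frees the homoallylic C2 hydroxymethyl group in F8.
- Hydrogenation with [Ir(cod)(PCy3)(py)]PF6 (H2, CH2Cl2) is directed by that hydroxyl, so hydrogen should reach C3 on the face of the C2 hydroxymethyl group and leave the C3 benzyloxymethyl group trans, which is 16.

Step 2. Conjugate addition to the electron-rich iminium ion may be sluggish, and the amine may open the product cyclopropane, so conversion and enantiomeric purity could erode. The fallback separates the two bond formations; it sets out from 2 and comes back at 4. The same (S)-catalyst adds commercial dimethyl malonate to 2 (EtOH, 0 °C) to give the aldehyde dimethyl 2-[(1R)-1-[4-(benzyloxy)-3-methoxyphenyl]-3-oxopropyl]malonate F9. Iodine and DBU (CH2Cl2, 0 °C) then iodinate the malonate carbon to the iodomalonate F10, which is not isolated; intramolecular alkylation of the aldehyde enolate closes the three-membered ring to the trans cyclopropane 4.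

**Further compounds**
F1 | step 6 | dimethyl 2-[(2R)-1-[4-(benzyloxy)-3-methoxyphenyl]-1-methoxy-3-{[tri(propan-2-yl)silyl]oxy}propan-2-yl]malonate (both epimers at the methoxy-bearing carbon) | COC(=O)C(C(=O)OC)[C@H](CO[Si](C(C)C)(C(C)C)C(C)C)C(OC)c1ccc(OCc2ccccc2)c(OC)c1
F2 | step 6 | dimethyl 2-[4-(benzyloxy)-3-methoxybenzyl]-2-[(2R)-1-[4-(benzyloxy)-3-methoxyphenyl]-1-methoxy-3-{[tri(propan-2-yl)silyl]oxy}propan-2-yl]malonate (both epimers at the methoxy-bearing carbon) | COC(=O)C(Cc1ccc(OCc2ccccc2)c(OC)c1)(C(=O)OC)[C@H](CO[Si](C(C)C)(C(C)C)C(C)C)C(OC)c1ccc(OCc2ccccc2)c(OC)c1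
F3 | step 7 | C3 phenylselanyl derivative of 12, methyl 7-(benzyloxy)-1-[4-(benzyloxy)-3-methoxyphenyl]-6-methoxy-3-(phenylselanyl)-2-({[tri(propan-2-yl)silyl]oxy}methyl)-1,2,3,4-tetrahydronaphthalene-3-carboxylate, C1 and C2 as in 12 | COc1cc([C@H]2c3cc(OCc4ccccc4)c(OC)cc3CC([Se]c3ccccc3)(C(=O)OC)[C@@H]2CO[Si](C(C)C)(C(C)C)C(C)C)ccc1OCc1ccccc1
F4 | step 7 | selenoxide of F3 (not isolated) | COc1cc([C@H]2c3cc(OCc4ccccc4)c(OC)cc3CC([Se](=O)c3ccccc3)(C(=O)OC)[C@@H]2CO[Si](C(C)C)(C(C)C)C(C)C)ccc1OCc1ccccc1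
F5 | step 7 | methyl (1S,2R)-7-(benzyloxy)-1-[4-(benzyloxy)-3-methoxyphenyl]-6-methoxy-2-({[tri(propan-2-yl)silyl]oxy}methyl)-1,2-dihydronaphthalene-3-carboxylate | COc1cc([C@H]2c3cc(OCc4ccccc4)c(OC)cc3C=C(C(=O)OC)[C@@H]2CO[Si](C(C)C)(C(C)C)C(C)C)ccc1OCc1ccccc1
F6 | step 7 | [(1S,2R)-7-(benzyloxy)-1-[4-(benzyloxy)-3-methoxyphenyl]-6-methoxy-2-({[tri(propan-2-yl)silyl]oxy}methyl)-1,2-dihydronaphthalen-3-yl]methanol | COc1cc([C@H]2c3cc(OCc4ccccc4)c(OC)cc3C=C(CO)[C@@H]2CO[Si](C(C)C)(C(C)C)C(C)C)ccc1OCc1ccccc1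
F7 | step 7 | benzyl ether of F6 at the allylic hydroxyl | COc1cc([C@H]2c3cc(OCc4ccccc4)c(OC)cc3C=C(COCc3ccccc3)[C@@H]2CO[Si](C(C)C)(C(C)C)C(C)C)ccc1OCc1ccccc1
F8 | step 7 | [(1S,2R)-7-(benzyloxy)-3-[(benzyloxy)methyl]-1-[4-(benzyloxy)-3-methoxyphenyl]-6-methoxy-1,2-dihydronaphthalen-2-yl]methanol | COc1cc([C@H]2c3cc(OCc4ccccc4)c(OC)cc3C=C(COCc3ccccc3)[C@@H]2CO)ccc1OCc1ccccc1
F9 | step 2 | dimethyl 2-[(1R)-1-[4-(benzyloxy)-3-methoxyphenyl]-3-oxopropyl]malonate | COC(=O)C(C(=O)OC)[C@@H](CC=O)c1ccc(OCc2ccccc2)c(OC)c1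
F10 | step 2 | dimethyl 2-iodo-2-[(1S)-1-[4-(benzyloxy)-3-methoxyphenyl]-3-oxopropyl]malonate (not isolated) | COC(=O)C(I)(C(=O)OC)[C@@H](CC=O)c1ccc(OCc2ccccc2)c(OC)c1
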